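**Retrosynthetic overview**
1. Target 6 is cut at the ester C–O bond into (Z)-sinapyl alcohol 4 and the prochiral 3-hydroxy-3-methylglutaric anhydride 5. The ring opening that picks one of the two enantiotopic carbonyls forms this bond and sets C3 as (R) in the last step.
2. 4 comes from the arylpropargyl alcohol 3 by cis-semihydrogenation, which sets the Z geometry.
3. 3 comes from 4-bromo-2,6-dimethoxyphenol 1 and propargyl alcohol 2 by aryl–alkynyl coupling.
4. No ring is formed: the arene is bought with 1, the anhydride ring of 5 is opened in the last step, and no protecting group is used.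

Assumption: 1, 2 and 5 are bought. The sense of induction in step 3 cannot be read from precedent, so the first run (chiral HPLC, optical rotation against the natural product) settles the choice between the quinine- and quinidine-derived catalysts.

**Step 1**
Reactants: 1 4-bromo-2,6-dimethoxyphenol; 2 prop-2-yn-1-ol (propargyl alcohol, 1.3 equiv)
Product: 3 3-(4-hydroxy-3,5-dimethoxyphenyl)prop-2-yn-1-ol
Conditions: [Pd(allyl)Cl]2 (2.5 mol %), P(t-Bu)3 (10 mol %), DABCO (2.5 equiv), degassed MeCN, 25 to 40 °C
Reagents that add atoms: none
Why: Copper-free Sonogashira (Heck–Cassar) alkynylation, in which zerovalent palladium carrying the bulky, electron-rich P(t-Bu)3 adds to the electron-rich C–Br bond near room temperature and the absence of copper rules out Glaser dimerisation of 2 and copper-mediated oxidative coupling of the syringyl phenol, the free phenol and primary alcohol being spectators.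

**Step 2**
Reactants: 3 3-(4-hydroxy-3,5-dimethoxyphenyl)prop-2-yn-1-ol
Product: 4 (Z)-sinapyl alcohol, 4-[(1Z)-3-hydroxyprop-1-en-1-yl]-2,6-dimethoxyphenol
Conditions: H2 (1 atm), Pd/CaCO3 poisoned with Pb(OAc)2 (Lindlar catalyst, 10 wt %), quinoline (0.2 equiv), EtOAc, 20 °C, stopped at 1.0 equiv H2, light excluded
Reagents that add atoms: none
Why: Lindlar semihydrogenation, in which syn delivery of H2 on the lead- and quinoline-poisoned palladium surface gives the Z alkene and the poisoned surface releases the alkene before it is reduced further or its allylic C–O bond is cleaved; no stereocentre is formed, only the Z geometry.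

**Step 3**
Reactants: 4 (Z)-sinapyl alcohol (1.0 equiv); 5 3-hydroxy-3-methylglutaric anhydride (4-hydroxy-4-methyloxane-2,6-dione, 1.3 equiv)
Product: 6 (3R)-3-hydroxy-5-{[(2Z)-3-(4-hydroxy-3,5-dimethoxyphenyl)prop-2-en-1-yl]oxy}-3-methyl-5-oxopentanoic acid (target)
Conditions: 9-amino-9-deoxy-epi-quinine or -epi-quinidine 3,5-bis(trifluoromethyl)benzenesulfonamide (10 mol %, pseudoenantiomer chosen for 3R), 2-MeTHF (0.3 M), −20 °C, 48–72 h, dark; cold aq. NaH2PO4 (pH 4) wash, C18 chromatography
Reagents that add atoms: none
Why: Proposed new method: enantiotopic-carbonyl-selective alcoholysis of the unprotected prochiral anhydride 5 (a centre carrying CH3 and OH, not H and one substituent) by a functionalised allylic alcohol used as the limiting partner; the quinuclidine nitrogen acts as general base for the primary OH of 4 while the sulfonamide N–H binds the carbonyl under attack, and the pseudo-axial tertiary OH of 5 (CH3 pseudo-equatorial) donates a third hydrogen bond to a sulfonyl oxygen, so that only one of the two enantiotopic C=O groups can sit in the N–H/quinuclidine cleft with this contact intact, which sets C3 as (R) and tells OH from CH3 by hydrogen bonding rather than by size; the hindered, hydrogen-bonded phenol is not acylated under general-base catalysis at −20 °C and the Z alkene is untouched; the closest known reaction type is the cinchona sulfonamide-, thiourea- or squaramide-catalysed desymmetrising methanolysis of 3-monosubstituted glutaric anhydrides.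

**Compound list**
1 | 4-bromo-2,6-dimethoxyphenol | COc1cc(Br)cc(OC)c1O | starting material
2 | prop-2-yn-1-ol (propargyl alcohol) | C#CCO | starting material
3 | 3-(4-hydroxy-3,5-dimethoxyphenyl)prop-2-yn-1-ol | COc1cc(C#CCO)cc(OC)c1O | intermediate
4 | (Z)-sinapyl alcohol, 4-[(1Z)-3-hydroxyprop-1-en-1-yl]-2,6-dimethoxyphenol | COc1cc(/C=C\CO)cc(OC)c1O | intermediate
5 | 3-hydroxy-3-methylglutaric anhydride (4-hydroxy-4-methyloxane-2,6-dione) | CC1(O)CC(=O)OC(=O)C1 | starting material
6 | (3R)-3-hydroxy-5-{[(2Z)-3-(4-hydroxy-3,5-dimethoxyphenyl)prop-2-en-1-yl]oxy}-3-methyl-5-oxopentanoic acid | COc1cc(/C=C\COC(=O)C[C@](C)(O)CC(=O)O)cc(OC)c1O | target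

**Step count**
Total steps: 3. Longest linear sequence: 3 (1 → 3 → 4 → 6).

**Steps most likely to fail, with fallbacks**

1. Step 3 (the proposed new reaction). The risks are low ee because CH3 and OH are close in size, and slow turnover at near 1:1 stoichiometry. The fallback uses known chemistry, sets out from 4 and 5 and comes back at 6. Non-selective opening of 5 by 4 with Et3N (1.5 equiv) and DMAP (5 mol %) in THF at 0 °C, the routine way to 3-hydroxy-3-methylglutaryl monoesters, gives racemic (Z)-sinapyl hydrogen 3-hydroxy-3-methylglutarate F1. Preparative chiral SFC (amylose tris(3,5-dimethylphenylcarbamate) phase, CO2/MeOH with 0.1% HCO2H) resolves it into 6 and the (3S) enantiomer F2, so the configuration comes from a resolution and not from catalysis.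

2. Step 2. The risks are over-reduction to the saturated alcohol, leakage of Z to E, and the sensitivity of 4. The fallback sets out from 3 and comes back at 4. Trans-hydroalumination of 3 with NaAlH2(OCH2CH2OCH3)2 (3.5 equiv, THF, 0 to 20 °C) and aqueous work-up give (E)-sinapyl alcohol F3, where over-reduction cannot occur. Contra-thermodynamic E-to-Z isomerisation by triplet energy transfer (fac-Ir(ppy)3 1 mol %, 450 nm LEDs, degassed MeCN, 20 °C) then enriches 4, which is separated on AgNO3-impregnated silica while the E fraction is recycled.

3. Step 1. The risks are sluggish oxidative addition into the phenoxide-like bromide and oligomerisation of 2. The fallback sets out from 2 and comes back at 4, so it replaces steps 1 and 2 together. LiAlH4 (THF, 0 to 20 °C) converts 2 by trans-hydroalumination into the cyclic lithium alkenylalanate F4 (not isolated), which is quenched at −78 °C with Bu3SnOTf to give (Z)-3-(tributylstannyl)prop-2-en-1-ol F5. Stille coupling of F5 with 1 (Pd(P(t-Bu)3)2 3 mol %, CsF 2.2 equiv, dioxane, 60 °C) runs with retention of alkene geometry and gives 4 directly, the Z geometry coming from the stannane and not from an alkyne reduction.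

**Further compounds**
F1 | step 3 | racemic (Z)-sinapyl hydrogen 3-hydroxy-3-methylglutarate | COc1cc(/C=C\COC(=O)CC(C)(O)CC(=O)O)cc(OC)c1O
F2 | step 3 | (3S)-3-hydroxy-5-{[(2Z)-3-(4-hydroxy-3,5-dimethoxyphenyl)prop-2-en-1-yl]oxy}-3-methyl-5-oxopentanoic acid | COc1cc(/C=C\COC(=O)C[C@@](C)(O)CC(=O)O)cc(OC)c1O
F3 | step 2 | (E)-sinapyl alcohol, 4-[(1E)-3-hydroxyprop-1-en-1-yl]-2,6-dimethoxyphenol | COc1cc(/C=C/CO)cc(OC)c1O
F4 | step 1 | lithium 2,2-dihydrido-2,5-dihydro-1,2-oxaluminol-2-uide (cyclic alkenylalanate, not isolated) | [Li+].[AlH2-]1OCC=C1
F5 | step 1 | (Z)-3-(tributylstannyl)prop-2-en-1-ol | CCCC[Sn](CCCC)(CCCC)/C=C\CO
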